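Everything rests on cutting ring A of the benzofuran at C4–C5 and C3a–C7a. Ring A is a 1,2,4,5-tetrasubstituted resorcinol (oxygen on C7a and C6, prenyl on C5, C3 on C3a), which is the pattern a γ-prenylated acetoacetate diene delivers when it adds to a terminal ynone and aromatizes. One operation therefore builds ring A with all four substituents in place and, through a mixed-silyl diene (O3 triisopropylsilyl, O1 trimethylsilyl), with O6 already protected and O7a free. The precursors are a (3Z)-silyloxytriene and a benzyl ethynyl ketone carrying ring C. Diazo transfer, O–H insertion (O1–C2), O-methylation at C3 and desilylation complete the target.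

Key step: step 7

Remark: the target is achiral. The enoate geometry of the silyl enol ether and the ketene-acetal geometry of the diene are left open because both are lost in the next bond-forming event. The C2 centre of the coumaranone is racemic and is erased by the following enolization.
Remark: the labels O1, C2 to C7a follow the benzofuran numbering of the target. Metalated forms (enolates, magnesium adducts) are treated as reactive states of the numbered compounds.

Step 1
Reactants: 1 methyl acetoacetate; 2 prenyl bromide (1-bromo-3-methylbut-2-ene)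
Product: 3 methyl 7-methyl-3-oxooct-6-enoate
Conditions: NaH (1.1 eq), THF, 0 °C; n-BuLi (1.05 eq), 0 °C; 2 (1.0 eq), 0 → 20 °C; aq. HCl quench
Reagents that add atoms: none
Why: Weiler dianion alkylation, in which the terminal (γ) carbanion of the acetoacetate dianion is the more reactive centre and is alkylated by the primary allylic bromide in an SN2 reaction, so the prenyl group sits on the carbon that becomes C5.

Step 2
Reactants: 3 methyl 7-methyl-3-oxooct-6-enoate
Product: 4 methyl 7-methyl-3-(triisopropylsilyloxy)octa-2,6-dienoate (2E/2Z mixture, used as such)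
Conditions: iPr3SiOTf (1.1 eq), Et3N (1.5 eq), CH2Cl2, 0 → 20 °C
Reagents that add atoms: triisopropylsilyl trifluoromethanesulfonate, CC(C)[Si](OS(=O)(=O)C(F)(F)F)(C(C)C)C(C)C
Why: Silyl triflate/amine O-silylation of the β-keto ester at the ketone oxygen (silyl enol ether formation) gives the conjugated β-silyloxy enoate, and the bulky silyl group is placed here because this oxygen becomes O6 and must stay protected until the last step.

Step 3
Reactants: 4 methyl 7-methyl-3-(triisopropylsilyloxy)octa-2,6-dienoate
Product: 5 (3Z)-1-methoxy-7-methyl-3-(triisopropylsilyloxy)-1-(trimethylsilyloxy)octa-1,3,6-triene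
Conditions: LiN(iPr)2 (commercial solution, 1.15 eq), THF, −78 °C; Me3SiCl (1.3 eq), −78 → 0 °C; evaporation, pentane, filtration under argon, used crude and amine-free
Reagents that add atoms: chlorotrimethylsilane, C[Si](C)(C)Cl
Why: Kinetic γ-deprotonation of the β-silyloxy enoate gives the ester dienolate, which Me3SiCl silylates on oxygen to the ketene silyl acetal (the standard preparation of 1-alkoxy-1,3-bis(silyloxy)dienes), and the 3Z isomer with the chain cis to the silyloxy group is expected to predominate because it avoids allylic strain with C2.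

Step 4
Reactants: 6 3-hydroxy-4-methoxyphenylacetic acid
Product: 7 2-(3-hydroxy-4-methoxyphenyl)-N-methoxy-N-methylacetamide
Conditions: MeNHOMe·HCl (1.2 eq), EDC·HCl (1.2 eq), N-methylmorpholine (2.5 eq), CH2Cl2, 0 → 20 °C
Reagents that add atoms: N,O-dimethylhydroxylamine hydrochloride, CNOC.Cl
Why: Carbodiimide amide coupling, in which the O-acylisourea is captured by the α-effect amine much faster than by the weakly nucleophilic guaiacol-type phenol, so the Weinreb amide should form without phenol protection.

Step 5
Reactants: 7 2-(3-hydroxy-4-methoxyphenyl)-N-methoxy-N-methylacetamide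
Product: 8 N-methoxy-2-[4-methoxy-3-(triisopropylsilyloxy)phenyl]-N-methylacetamide
Conditions: iPr3SiCl (1.2 eq), imidazole (2.5 eq), DMF, 20 °C
Reagents that add atoms: chlorotriisopropylsilane, CC(C)[Si](Cl)(C(C)C)C(C)C
Why: Imidazole-promoted silylation of the only OH gives an aryl triisopropylsilyl ether that should withstand the Grignard reagent, amidine base, carbonate and mild acid used later and is cleaved by fluoride.

Step 6
Reactants: 8 N-methoxy-2-[4-methoxy-3-(triisopropylsilyloxy)phenyl]-N-methylacetamide; 9 ethynylmagnesium bromide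
Product: 10 1-[4-methoxy-3-(triisopropylsilyloxy)phenyl]but-3-yn-2-one
Conditions: HC≡CMgBr (0.5 M in THF, 2.0 eq), THF, −20 → 0 °C; inverse quench into cold 1 M aq. HCl; rapid chromatography, stored cold, used promptly
Reagents that add atoms: none
Why: Weinreb ketone synthesis, in which the magnesium-chelated tetrahedral adduct does not collapse before the quench so only one acetylide adds, and the inverse acidic quench protonates the released N,O-dimethylhydroxylamine before it can add to the ynone in conjugate fashion.

Step 7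
Reactants: 5 (3Z)-1-methoxy-7-methyl-3-(triisopropylsilyloxy)-1-(trimethylsilyloxy)octa-1,3,6-triene (1.5 eq); 10 1-[4-methoxy-3-(triisopropylsilyloxy)phenyl]but-3-yn-2-one
Product: 13 1-[2-hydroxy-5-(3-methylbut-2-enyl)-4-(triisopropylsilyloxy)phenyl]-2-[4-methoxy-3-(triisopropylsilyloxy)phenyl]ethanone, via ketal cycloadduct 11 (not isolated), via aryl trimethylsilyl ether 12 (not isolated)
Conditions: toluene, −20 → 45 °C, argon; then PPTS (0.2 eq), MeOH, 20 °C
Reagents that add atoms: none
Why: The electron-rich diene 5 and the electron-poor ynone 10 combine in a thermal normal-demand [4+2] cycloaddition (or, equivalently, Mukaiyama–Michael addition followed by Claisen-type closure of the allenolate onto the ketene-acetal carbon), the prenyl-bearing diene terminus bonding to the alkyne CH (C5–C4) and the ketene-acetal carbon to the acyl-bearing alkyne carbon (C7a–C3a); 11 then loses methanol across the ring to give arene 12, whose labile aryl trimethylsilyl ether is methanolysed by PPTS/MeOH while the triisopropylsilyl ether on O6 stays. The closest known reaction type is the aromatizing Diels–Alder reaction of 1-alkoxy-1,3-bis(silyloxy)buta-1,3-dienes with alkynyl ketones and esters, which gives 4-hydroxysalicyl derivatives. Ring A is closed as a six-membered carbocycle by intermolecular [4+2] annulation of two acyclic partners, both ring bonds arising in the same operation. The two sp3 carbons of 11 are formed without control and both become sp2 on aromatization, so no stereocentre has to be set. The step needs regioselectivity (C5 to C4, C7a to C3a), and this is secured by the match of the largest HOMO coefficient at the alkyl-bearing diene terminus with the largest LUMO coefficient at the unsubstituted β-carbon of the ynone, which is also its sterically open end. The 3Z enol ether keeps the prenyl chain outside the s-cis diene, and the absence of a Lewis acid disfavours 1,2-addition to the ketone.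

Step 8
Reactants: 13 1-[2-hydroxy-5-(3-methylbut-2-enyl)-4-(triisopropylsilyloxy)phenyl]-2-[4-methoxy-3-(triisopropylsilyloxy)phenyl]ethanone
Product: 14 2-diazo-1-[2-hydroxy-5-(3-methylbut-2-enyl)-4-(triisopropylsilyloxy)phenyl]-2-[4-methoxy-3-(triisopropylsilyloxy)phenyl]ethanone
Conditions: 4-acetamidobenzenesulfonyl azide (1.3 eq), DBU (2.5 eq), MeCN, 0 → 20 °C; pH 7 buffer work-up, short silica plug
Reagents that add atoms: 4-acetamidobenzenesulfonyl azide, CC(=O)Nc1ccc(cc1)S(=O)(=O)N=[N+]=[N-]
Why: Regitz diazo transfer, for which the methylene flanked by ring C and the ketone is about as acidic as that of deoxybenzoins and aryl acetates that react under these conditions, with the extra DBU accounting for the chelated phenol and with the silyl ethers and the prenyl alkene inert.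

Step 9
Reactants: 14 2-diazo-1-[2-hydroxy-5-(3-methylbut-2-enyl)-4-(triisopropylsilyloxy)phenyl]-2-[4-methoxy-3-(triisopropylsilyloxy)phenyl]ethanone
Product: 15 rac-2-[4-methoxy-3-(triisopropylsilyloxy)phenyl]-5-(3-methylbut-2-enyl)-6-(triisopropylsilyloxy)-1-benzofuran-3(2H)-one
Conditions: Rh2(OAc)4 (1 mol %), CH2Cl2, 20 °C, argon; filtered through silica under argon and used at once
Reagents that add atoms: none
Why: Dirhodium-carbene O–H insertion, in which loss of N2 gives an aryl ketocarbene that the neighbouring phenolic OH captures through an oxonium ylide and proton shift, closing O1–C2 as a five-membered ring faster than cyclopropanation of the remote prenyl alkene or Wolff rearrangement, with C2 formed racemic and erased in step 10.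

Step 10
Reactants: 15 rac-2-[4-methoxy-3-(triisopropylsilyloxy)phenyl]-5-(3-methylbut-2-enyl)-6-(triisopropylsilyloxy)-1-benzofuran-3(2H)-one
Product: 16 3-methoxy-2-[4-methoxy-3-(triisopropylsilyloxy)phenyl]-5-(3-methylbut-2-enyl)-6-(triisopropylsilyloxy)-1-benzofuran
Conditions: K2CO3 (anhydrous, 3 eq), Me2SO4 (1.5 eq), degassed acetone, 20 → 40 °C, argon
Reagents that add atoms: dimethyl sulfate, COS(=O)(=O)OC
Why: Enolate O-alkylation, in which the potassium enolate of the 2-aryl coumaranone is a 3-oxidobenzofuran whose C2 is tertiary and hindered, so the hard electrophile dimethyl sulfate should attack oxygen and the product gains benzofuran aromaticity, while anhydrous carbonate in acetone leaves the aryl silyl ethers in place.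

Step 11
Reactants: 16 3-methoxy-2-[4-methoxy-3-(triisopropylsilyloxy)phenyl]-5-(3-methylbut-2-enyl)-6-(triisopropylsilyloxy)-1-benzofuran
Product: 17 2-(3-hydroxy-4-methoxyphenyl)-3-methoxy-5-(3-methylbut-2-enyl)-1-benzofuran-6-ol (target)
Conditions: Bu4NF (2.4 eq), AcOH (2.4 eq), THF, 0 → 20 °C, argon
Reagents that add atoms: none
Why: Fluoride-driven cleavage of both aryl silyl ethers (Si–F bond formation), buffered with acetic acid so that the electron-rich phenols are not held as phenolates, with the prenyl group and the C3 methyl ether untouched.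

Compound list
1 | methyl acetoacetate | COC(=O)CC(C)=O | starting material
2 | prenyl bromide (1-bromo-3-methylbut-2-ene) | CC(C)=CCBr | starting material
3 | methyl 7-methyl-3-oxooct-6-enoate | COC(=O)CC(=O)CCC=C(C)C | intermediate
4 | methyl 7-methyl-3-(triisopropylsilyloxy)octa-2,6-dienoate (2E/2Z mixture) | COC(=O)C=C(CCC=C(C)C)O[Si](C(C)C)(C(C)C)C(C)C | intermediate
5 | (3Z)-1-methoxy-7-methyl-3-(triisopropylsilyloxy)-1-(trimethylsilyloxy)octa-1,3,6-triene (C1=C2 geometry open) | CC(C)=CC/C=C(O[Si](C(C)C)(C(C)C)C(C)C)/C=C(OC)O[Si](C)(C)C | intermediate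
6 | 3-hydroxy-4-methoxyphenylacetic acid | COc1ccc(CC(=O)O)cc1O | starting material
7 | 2-(3-hydroxy-4-methoxyphenyl)-N-methoxy-N-methylacetamide | COc1ccc(CC(=O)N(C)OC)cc1O | intermediate
8 | N-methoxy-2-[4-methoxy-3-(triisopropylsilyloxy)phenyl]-N-methylacetamide | COc1ccc(CC(=O)N(C)OC)cc1O[Si](C(C)C)(C(C)C)C(C)C | intermediate
9 | ethynylmagnesium bromide | C#C[Mg]Br | starting material
10 | 1-[4-methoxy-3-(triisopropylsilyloxy)phenyl]but-3-yn-2-one | COc1ccc(CC(=O)C#C)cc1O[Si](C(C)C)(C(C)C)C(C)C | intermediate
11 | 1-[6-methoxy-3-(3-methylbut-2-enyl)-4-(triisopropylsilyloxy)-6-(trimethylsilyloxy)cyclohexa-1,4-dien-1-yl]-2-[4-methoxy-3-(triisopropylsilyloxy)phenyl]ethanone (racemic diastereomer mixture, not isolated) | COC1(O[Si](C)(C)C)C=C(O[Si](C(C)C)(C(C)C)C(C)C)C(CC=C(C)C)C=C1C(=O)Cc1ccc(OC)c(O[Si](C(C)C)(C(C)C)C(C)C)c1 | intermediate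
12 | 1-[5-(3-methylbut-2-enyl)-4-(triisopropylsilyloxy)-2-(trimethylsilyloxy)phenyl]-2-[4-methoxy-3-(triisopropylsilyloxy)phenyl]ethanone (not isolated) | C[Si](C)(C)Oc1cc(O[Si](C(C)C)(C(C)C)C(C)C)c(CC=C(C)C)cc1C(=O)Cc1ccc(OC)c(O[Si](C(C)C)(C(C)C)C(C)C)c1 | intermediate
13 | 1-[2-hydroxy-5-(3-methylbut-2-enyl)-4-(triisopropylsilyloxy)phenyl]-2-[4-methoxy-3-(triisopropylsilyloxy)phenyl]ethanone | COc1ccc(CC(=O)c2cc(CC=C(C)C)c(O[Si](C(C)C)(C(C)C)C(C)C)cc2O)cc1O[Si](C(C)C)(C(C)C)C(C)C | intermediate
14 | 2-diazo-1-[2-hydroxy-5-(3-methylbut-2-enyl)-4-(triisopropylsilyloxy)phenyl]-2-[4-methoxy-3-(triisopropylsilyloxy)phenyl]ethanone | COc1ccc(C(=[N+]=[N-])C(=O)c2cc(CC=C(C)C)c(O[Si](C(C)C)(C(C)C)C(C)C)cc2O)cc1O[Si](C(C)C)(C(C)C)C(C)C | intermediate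
15 | rac-2-[4-methoxy-3-(triisopropylsilyloxy)phenyl]-5-(3-methylbut-2-enyl)-6-(triisopropylsilyloxy)-1-benzofuran-3(2H)-one | COc1ccc(C2Oc3cc(O[Si](C(C)C)(C(C)C)C(C)C)c(CC=C(C)C)cc3C2=O)cc1O[Si](C(C)C)(C(C)C)C(C)C | intermediate
16 | 3-methoxy-2-[4-methoxy-3-(triisopropylsilyloxy)phenyl]-5-(3-methylbut-2-enyl)-6-(triisopropylsilyloxy)-1-benzofuran | COc1ccc(-c2oc3cc(O[Si](C(C)C)(C(C)C)C(C)C)c(CC=C(C)C)cc3c2OC)cc1O[Si](C(C)C)(C(C)C)C(C)C | intermediate
17 | 2-(3-hydroxy-4-methoxyphenyl)-3-methoxy-5-(3-methylbut-2-enyl)-1-benzofuran-6-ol | COc1ccc(-c2oc3cc(O)c(CC=C(C)C)cc3c2OC)cc1O | target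

Total step count: 11
Longest linear sequence: 8 steps (steps 1–3 or steps 4–6, then steps 7–11)

Steps most likely to fail

Step 7. The cycloaddition of the hindered, terminally alkylated diene may be so slow that ynone oligomerization or 1,2-addition of the diene to the ketone takes over. The fallback takes ring A from an aromatic building block instead of constructing it; it sets out from Weinreb amide 8 and bromide 2 and returns at 13. Commercial 4,6-dibromobenzene-1,3-diol F1 would be protected (MeOCH2Cl, iPr2NEt, CH2Cl2) as 1,5-dibromo-2,4-bis(methoxymethoxy)benzene F2. One bromine–lithium exchange (n-BuLi, 1.0 eq, THF, −78 °C), transmetalation with CuBr·SMe2 and alkylation with 2 should give 1-bromo-2,4-bis(methoxymethoxy)-5-(3-methylbut-2-enyl)benzene F3. A second exchange and acylation of the aryllithium by 8 should give 1-[2,4-bis(methoxymethoxy)-5-(3-methylbut-2-enyl)phenyl]-2-[4-methoxy-3-(triisopropylsilyloxy)phenyl]ethanone F4. Aqueous HCl in MeOH at 20 °C should remove both acetals to give 1-[2,4-dihydroxy-5-(3-methylbut-2-enyl)phenyl]-2-[4-methoxy-3-(triisopropylsilyloxy)phenyl]ethanone F5. Silylation of the non-chelated O6–H (iPr3SiCl, imidazole, CH2Cl2, 0 °C) then gives 13.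

Step 8. Deprotonation of the chelated phenol may suppress enolization of the methylene so that diazo transfer stalls, or the hydroxy diazo ketone may decompose during isolation. The fallback closes O1–C2 by substitution at an oxygenated C2 instead of by carbene insertion; it sets out from 13 and returns at 15, so step 9 is bypassed. The dianion of 13 (KN(SiMe3)2, 2.2 eq, THF, −78 °C) would be hydroxylated with 2-(phenylsulfonyl)-3-phenyloxaziridine to give rac-2-hydroxy-1-[2-hydroxy-5-(3-methylbut-2-enyl)-4-(triisopropylsilyloxy)phenyl]-2-[4-methoxy-3-(triisopropylsilyloxy)phenyl]ethanone F6. Intramolecular Mitsunobu etherification (PPh3, diisopropyl azodicarboxylate, THF, 0 °C) with the ortho phenol as nucleophile should then give 15.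

Step 10. The ambident enolate may be methylated on C2 instead of on oxygen, or may be oxidized by air at C2. The fallback forms the enol ether under acid catalysis without any enolate; it sets out from 15 and returns at 16. Trimethyl orthoformate in MeOH with catalytic PPTS at 50 °C should convert the ketone into rac-3,3-dimethoxy-2-[4-methoxy-3-(triisopropylsilyloxy)phenyl]-5-(3-methylbut-2-enyl)-6-(triisopropylsilyloxy)-2,3-dihydro-1-benzofuran F7, which loses methanol under the same conditions and aromatizes to 16.

Further compounds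
F1 | step 7 | 4,6-dibromobenzene-1,3-diol (commercial) | Oc1cc(O)c(Br)cc1Br
F2 | step 7 | 1,5-dibromo-2,4-bis(methoxymethoxy)benzene | COCOc1cc(OCOC)c(Br)cc1Br
F3 | step 7 | 1-bromo-2,4-bis(methoxymethoxy)-5-(3-methylbut-2-enyl)benzene | COCOc1cc(OCOC)c(CC=C(C)C)cc1Br
F4 | step 7 | 1-[2,4-bis(methoxymethoxy)-5-(3-methylbut-2-enyl)phenyl]-2-[4-methoxy-3-(triisopropylsilyloxy)phenyl]ethanone | COCOc1cc(OCOC)c(CC=C(C)C)cc1C(=O)Cc1ccc(OC)c(O[Si](C(C)C)(C(C)C)C(C)C)c1
F5 | step 7 | 1-[2,4-dihydroxy-5-(3-methylbut-2-enyl)phenyl]-2-[4-methoxy-3-(triisopropylsilyloxy)phenyl]ethanone | COc1ccc(CC(=O)c2cc(CC=C(C)C)c(O)cc2O)cc1O[Si](C(C)C)(C(C)C)C(C)C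
F6 | step 8 | rac-2-hydroxy-1-[2-hydroxy-5-(3-methylbut-2-enyl)-4-(triisopropylsilyloxy)phenyl]-2-[4-methoxy-3-(triisopropylsilyloxy)phenyl]ethanone | COc1ccc(C(O)C(=O)c2cc(CC=C(C)C)c(O[Si](C(C)C)(C(C)C)C(C)C)cc2O)cc1O[Si](C(C)C)(C(C)C)C(C)C
F7 | step 10 | rac-3,3-dimethoxy-2-[4-methoxy-3-(triisopropylsilyloxy)phenyl]-5-(3-methylbut-2-enyl)-6-(triisopropylsilyloxy)-2,3-dihydro-1-benzofuran | COc1ccc(C2Oc3cc(O[Si](C(C)C)(C(C)C)C(C)C)c(CC=C(C)C)cc3C2(OC)OC)cc1O[Si](C(C)C)(C(C)C)C(C)C
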